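## Retrosynthetic overview

- Target ⇒ (Si–O cleavage) ⇒ Z-selective Wittig disconnection of C6=C7 into a C1–C6 ylide (E-allylic silyl ether) and an α-acetoxy ketone that carries C7, C8, C19 and the whole stereotriad.
- Key disconnection: the C8–C9 bond of that ketone, made by xanthate-transfer radical addition of an acetoxyacetonyl radical to the vinyl group of the unprotected hydroxy-oxolane.
- The oxolane is the only ring. It is closed in the second step of its branch, before the radical coupling, by Shi epoxidation and 5-endo acid cyclisation of an anti-crotylation adduct.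
- C11/C12 come from Ir-catalysed anti-crotylation of 4-methylpent-3-en-1-ol; C1–C6 from Zr-catalysed carboalumination of 5-chloropent-1-yne; the C7/C8/C19 linchpin from 1,3-dichloroacetone.

Locants are those of the C20 chain: C1 = CH2OH end, C7 carries the acetoxymethyl carbon C19, C11 is the methyl-bearing methine, C12/C14/C15 are ring carbons.

Assumption: (R)-SEGPHOS is taken as the ligand antipode that gives the (3R,4S)-anti adduct 7 (and (+)-Ipc2BOMe likewise in the fallback); if the sense of induction is the reverse, the mirror-image ligand is used and nothing else changes.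

## Route

Step 1
Reactants: 1 1,3-dichloropropan-2-one
Product: 2 3-chloro-2-oxopropyl acetate
Conditions: KOAc (1 equiv), 1 (2.5 equiv), acetone, 40 °C; excess 1 distilled off
Reagents that add atoms: potassium acetate, CC(=O)[O-].[K+]
Why: SN2 displacement of one activated α-keto chloride by acetate, with excess 1 suppressing the diacetate.

Step 2
Reactants: 2 3-chloro-2-oxopropyl acetate
Product: 3 3-[(ethoxycarbonothioyl)sulfanyl]-2-oxopropyl acetate
Conditions: EtOC(S)SK (1.05 equiv), acetone, 0 °C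
Reagents that add atoms: potassium O-ethyl xanthate, CCOC(=S)[S-].[K+]
Why: SN2 displacement of the remaining α-keto chloride by the soft xanthate anion, which does not touch the acetate.

Step 3
Reactants: 4 4-methylpent-3-en-1-ol; 5 but-3-en-2-yl acetate (racemic)
Product: 7 (3R,4S)-3,7-dimethylocta-1,6-dien-4-ol, via 4-methylpent-3-enal 6 (not isolated)
Conditions: [Ir(cod)Cl]2 (2.5 mol%), (R)-SEGPHOS (5 mol%), 4-cyano-3-nitrobenzoic acid (10 mol%), Cs2CO3 (20 mol%), 5 (2 equiv), THF, 90 °C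
Reagents that add atoms: none
Why: Krische redox-neutral carbonyl crotylation (Ir transfer hydrogenation) dehydrogenates 4 to 6, and the (E)-σ-crotyl-iridium adds through a closed chair transition state that sets the anti C3/C4 pair (later C11/C12) under ligand control.

Step 4
Reactants: 7 (3R,4S)-3,7-dimethylocta-1,6-dien-4-ol
Product: 9 (3R,5S)-5-[(2R)-but-3-en-2-yl]-2,2-dimethyloxolan-3-ol, via epoxy alcohol 8 (not isolated)
Conditions: D-fructose-derived Shi ketone (30 mol%), Oxone, K2CO3, Bu4NHSO4, MeCN/DMM/aq. buffer pH 10.5, 0 °C; then CSA (10 mol%), CH2Cl2, 0 °C → rt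
Reagents that add atoms: Oxone (active component potassium peroxymonosulfate), [K+].[O-]S(=O)(=O)OO
Why: Shi asymmetric epoxidation takes the electron-rich trisubstituted alkene over the vinyl group and sets the epoxide CH (later C14, R) under catalyst control; acid-promoted 5-endo epoxide-opening etherification at the tertiary carbon by the C4 hydroxyl then closes the ring with both C–O stereocentres retained, giving the 3,5-trans oxolane.

Step 5
Reactants: 9 (3R,5S)-5-[(2R)-but-3-en-2-yl]-2,2-dimethyloxolan-3-ol; 3 3-[(ethoxycarbonothioyl)sulfanyl]-2-oxopropyl acetate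
Product: 11 (6R)-6-[(2S,4R)-4-hydroxy-5,5-dimethyloxolan-2-yl]-2-oxoheptyl acetate, via C10 xanthate adduct 10 (not isolated)
Conditions: 3 (1.5 equiv), dilauroyl peroxide (10 mol%, in portions), EtOAc, reflux; then (Me3Si)3SiH (1.5 equiv), AIBN (20 mol%), toluene, 80 °C
Reagents that add atoms: none
Why: Zard xanthate-transfer radical addition, in which the electrophilic acetoxyacetonyl radical adds to the terminal CH2 of the unactivated alkene to form the C8–C9 bond and degenerative xanthate transfer gives 10; its C–S bond is then reduced in a silyl-radical chain, and no stereocentre is formed or touched.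

Step 6
Reactants: 12 5-chloropent-1-yne
Product: 15 (2E)-6-chloro-3-methylhex-2-en-1-ol, via alkenylalane 13 (not isolated), via lithium alanate 14 (not isolated)
Conditions: Me3Al (2 equiv), Cp2ZrCl2 (20 mol%), CH2Cl2, 0 °C → rt; volatiles removed; n-BuLi (1 equiv), hexane/THF, −78 °C; (CH2O)n, −78 °C → rt
Reagents that add atoms: trimethylaluminium, C[Al](C)C; paraformaldehyde (as formaldehyde), C=O
Why: Negishi Zr-catalysed carboalumination adds Me–Al syn across the alkyne, fixing the E trisubstituted alkene, and the alanate is hydroxymethylated with retention of geometry.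

Step 7
Reactants: 15 (2E)-6-chloro-3-methylhex-2-en-1-ol
Product: 16 tert-butyl{[(2E)-6-chloro-3-methylhex-2-en-1-yl]oxy}dimethylsilane
Conditions: TBSCl, imidazole, CH2Cl2, rt
Reagents that add atoms: tert-butyldimethylsilyl chloride, CC(C)(C)[Si](C)(C)Cl
Why: Standard silyl ether formation, which keeps the C1 oxygen distinct from the C19 acetate until the last step.

Step 8
Reactants: 16 tert-butyl{[(2E)-6-chloro-3-methylhex-2-en-1-yl]oxy}dimethylsilane
Product: 18 [(4E)-6-{[tert-butyl(dimethyl)silyl]oxy}-4-methylhex-4-en-1-yl]triphenylphosphonium iodide, via alkyl iodide 17 (not isolated)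
Conditions: NaI (1.5 equiv), PPh3 (1.2 equiv), i-Pr2NEt (5 mol%), MeCN, reflux
Reagents that add atoms: triphenylphosphine, c1ccc(cc1)P(c1ccccc1)c1ccccc1; sodium iodide, [Na+].[I-]
Why: Finkelstein exchange followed by SN2 quaternisation of triphenylphosphine at the primary carbon, remote from the alkene.

Step 9
Reactants: 18 [(4E)-6-{[tert-butyl(dimethyl)silyl]oxy}-4-methylhex-4-en-1-yl]triphenylphosphonium iodide; 11 (6R)-6-[(2S,4R)-4-hydroxy-5,5-dimethyloxolan-2-yl]-2-oxoheptyl acetate
Product: 20 (2Z,6E)-8-{[tert-butyl(dimethyl)silyl]oxy}-2-{(4R)-4-[(2S,4R)-4-hydroxy-5,5-dimethyloxolan-2-yl]pentyl}-6-methylocta-2,6-dien-1-yl acetate, via ylide 19 (not isolated)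
Conditions: 18 (2.5 equiv), KHMDS (2.4 equiv), THF, −78 → 0 °C; then 11, −78 → −20 °C; cold NH4Cl quench
Reagents that add atoms: none
Why: Wittig olefination of an α-oxygenated ketone by a salt-free non-stabilised ylide (Still Z-selective variant) places the oxygenated CH2 cis to the incoming chain, giving the 2Z alkene; the excess ylide covers the free ring hydroxyl and the cold quench protects the acetate.

Step 10
Reactants: 20 (2Z,6E)-8-{[tert-butyl(dimethyl)silyl]oxy}-2-{(4R)-4-[(2S,4R)-4-hydroxy-5,5-dimethyloxolan-2-yl]pentyl}-6-methylocta-2,6-dien-1-yl acetate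
Product: 21 (2Z,6E)-8-hydroxy-2-{(4R)-4-[(2S,4R)-4-hydroxy-5,5-dimethyloxolan-2-yl]pentyl}-6-methylocta-2,6-dien-1-yl acetate
Conditions: HF·pyridine, pyridine, THF, 0 °C → rt
Reagents that add atoms: none
Why: Buffered fluoride desilylation removes the primary allylic TBS ether without acyl migration or loss of the allylic acetate.

## Compound list

1 | 1,3-dichloropropan-2-one | ClCC(=O)CCl | starting material
2 | 3-chloro-2-oxopropyl acetate | CC(=O)OCC(=O)CCl | intermediate
3 | 3-[(ethoxycarbonothioyl)sulfanyl]-2-oxopropyl acetate | CCOC(=S)SCC(=O)COC(C)=O | intermediate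
4 | 4-methylpent-3-en-1-ol | CC(C)=CCCO | starting material
5 | but-3-en-2-yl acetate (racemic) | CC(OC(C)=O)C=C | starting material
6 | 4-methylpent-3-enal | CC(C)=CCC=O | intermediate (not isolated)
7 | (3R,4S)-3,7-dimethylocta-1,6-dien-4-ol | C=C[C@@H](C)[C@@H](O)CC=C(C)C | intermediate
8 | (2S,3R)-1-[(2R)-3,3-dimethyloxiran-2-yl]-3-methylpent-4-en-2-ol | C=C[C@@H](C)[C@@H](O)C[C@H]1OC1(C)C | intermediate (not isolated)
9 | (3R,5S)-5-[(2R)-but-3-en-2-yl]-2,2-dimethyloxolan-3-ol | C=C[C@@H](C)[C@@H]1C[C@@H](O)C(C)(C)O1 | intermediate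
10 | (5RS,6S)-5-[(ethoxycarbonothioyl)sulfanyl]-6-[(2S,4R)-4-hydroxy-5,5-dimethyloxolan-2-yl]-2-oxoheptyl acetate | CCOC(=S)SC(CCC(=O)COC(C)=O)[C@@H](C)[C@@H]1C[C@@H](O)C(C)(C)O1 | intermediate (not isolated)
11 | (6R)-6-[(2S,4R)-4-hydroxy-5,5-dimethyloxolan-2-yl]-2-oxoheptyl acetate | CC(=O)OCC(=O)CCC[C@@H](C)[C@@H]1C[C@@H](O)C(C)(C)O1 | intermediate
12 | 5-chloropent-1-yne | C#CCCCCl | starting material
13 | [(1E)-5-chloro-2-methylpent-1-en-1-yl]dimethylalumane | C[Al](C)/C=C(\C)CCCCl | intermediate (not isolated)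
14 | lithium butyl[(1E)-5-chloro-2-methylpent-1-en-1-yl]dimethylaluminate | [Li+].CCCC[Al-](C)(C)/C=C(\C)CCCCl | intermediate (not isolated)
15 | (2E)-6-chloro-3-methylhex-2-en-1-ol | OC/C=C(\C)CCCCl | intermediate
16 | tert-butyl{[(2E)-6-chloro-3-methylhex-2-en-1-yl]oxy}dimethylsilane | CC(C)(C)[Si](C)(C)OC/C=C(\C)CCCCl | intermediate
17 | tert-butyl{[(2E)-6-iodo-3-methylhex-2-en-1-yl]oxy}dimethylsilane | CC(C)(C)[Si](C)(C)OC/C=C(\C)CCCI | intermediate (not isolated)
18 | [(4E)-6-{[tert-butyl(dimethyl)silyl]oxy}-4-methylhex-4-en-1-yl]triphenylphosphonium iodide | CC(C)(C)[Si](C)(C)OC/C=C(\C)CCC[P+](c1ccccc1)(c1ccccc1)c1ccccc1.[I-] | intermediate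
19 | tert-butyl(dimethyl){[(2E)-3-methyl-6-(triphenyl-λ5-phosphanylidene)hex-2-en-1-yl]oxy}silane | CC(C)(C)[Si](C)(C)OC/C=C(\C)CCC=P(c1ccccc1)(c1ccccc1)c1ccccc1 | intermediate (not isolated)
20 | (2Z,6E)-8-{[tert-butyl(dimethyl)silyl]oxy}-2-{(4R)-4-[(2S,4R)-4-hydroxy-5,5-dimethyloxolan-2-yl]pentyl}-6-methylocta-2,6-dien-1-yl acetate | CC(=O)OC/C(=C\CC/C(C)=C/CO[Si](C)(C)C(C)(C)C)CCC[C@@H](C)[C@@H]1C[C@@H](O)C(C)(C)O1 | intermediate
21 | (2Z,6E)-8-hydroxy-2-{(4R)-4-[(2S,4R)-4-hydroxy-5,5-dimethyloxolan-2-yl]pentyl}-6-methylocta-2,6-dien-1-yl acetate | CC(=O)OC/C(=C\CC/C(C)=C/CO)CCC[C@@H](C)[C@@H]1C[C@@H](O)C(C)(C)O1 | target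

## Step count and risks

Total steps: 10. Longest linear sequence: 5 (steps 3, 4, 5, 9, 10; the other two branches are equally long).

**Step 9 (most likely to fail).** The acyloxy ketone may give lower Z-selectivity than the ether-type α-alkoxy ketones for which this Wittig is established, and the acetate and free ring hydroxyl are exposed to a basic ylide. The fallback sets out from 11 and returns at 20; it takes the acetate off before the olefination and puts it back afterwards. K2CO3 in MeOH converts 11 into the keto diol (6R)-1-hydroxy-6-[(2S,4R)-4-hydroxy-5,5-dimethyloxolan-2-yl]heptan-2-one F1. 2-Methoxypropene with PPTS masks both hydroxyls to give (6R)-1-[(2-methoxypropan-2-yl)oxy]-6-{(2S,4R)-4-[(2-methoxypropan-2-yl)oxy]-5,5-dimethyloxolan-2-yl}heptan-2-one F2, an α-alkoxy ketone of the established class. Olefination with ylide 19 gives tert-butyl{[(2E,6Z,11R)-7-{[(2-methoxypropan-2-yl)oxy]methyl}-11-{(2S,4R)-4-[(2-methoxypropan-2-yl)oxy]-5,5-dimethyloxolan-2-yl}-3-methyldodeca-2,6-dien-1-yl]oxy}dimethylsilane F3. PPTS in MeOH at 0 °C removes both mixed ketals but not the TBS ether, giving (2Z,6E)-8-{[tert-butyl(dimethyl)silyl]oxy}-2-{(4R)-4-[(2S,4R)-4-hydroxy-5,5-dimethyloxolan-2-yl]pentyl}-6-methylocta-2,6-dien-1-ol F4. Acetyl chloride with 2,4,6-collidine at −78 °C acetylates the primary allylic hydroxyl in preference to the hindered ring hydroxyl and gives 20.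

**Step 3.** The transient β,γ-unsaturated aldehyde 6 can isomerise into conjugation under hot basic conditions, and the sense and level of induction rest on the assumption above. The fallback sets out from 4 and returns at 7; it replaces the catalytic hydrogen-borrowing process by a stoichiometric reagent-controlled allylboration at −78 °C. Dess–Martin oxidation of 4 (NaHCO3, CH2Cl2, 0 °C) gives 6, used at once as a cold solution. trans-But-2-ene is metalated with n-BuLi/KOt-Bu (−78 → −45 °C) and trapped with (+)-Ipc2BOMe, then BF3·OEt2, to give [(2E)-but-2-en-1-yl]bis[(1S,2R,3S,5S)-2,6,6-trimethylbicyclo[3.1.1]heptan-3-yl]borane F5. Addition of 6 at −78 °C through the Zimmerman–Traxler chair gives (3R,4S)-3,7-dimethylocta-1,6-dien-4-yl bis[(1S,2R,3S,5S)-2,6,6-trimethylbicyclo[3.1.1]heptan-3-yl]borinate F6, and NaOH/H2O2 work-up releases 7.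

**Step 5.** The radical chain runs on an unprotected alcohol and the reduction is telescoped; short chains, telomers or incomplete C–S reduction would cost material at the convergent point. The fallback sets out from 9 and returns at 11; it makes the same C8–C9 bond by a two-electron boron-ate 1,2-shift (Brown α-alkylation of an α-bromo ketone). 9-BBN (2.2 equiv, THF, rt) hydroborates the vinyl group and borylates the hydroxyl, giving 9-[(3R)-3-{(2S,4R)-4-[(9-borabicyclo[3.3.1]nonan-9-yl)oxy]-5,5-dimethyloxolan-2-yl}butyl]-9-borabicyclo[3.3.1]nonane F7. NaBr in acetone converts 2 into 3-bromo-2-oxopropyl acetate F8. F7, F8 and potassium 2,6-di-tert-butylphenoxide (THF, 0 °C) give, after aqueous ethanol work-up, ketone 11.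

## Further compounds

F1 | step 9 | (6R)-1-hydroxy-6-[(2S,4R)-4-hydroxy-5,5-dimethyloxolan-2-yl]heptan-2-one | OCC(=O)CCC[C@@H](C)[C@@H]1C[C@@H](O)C(C)(C)O1
F2 | step 9 | (6R)-1-[(2-methoxypropan-2-yl)oxy]-6-{(2S,4R)-4-[(2-methoxypropan-2-yl)oxy]-5,5-dimethyloxolan-2-yl}heptan-2-one | COC(C)(C)OCC(=O)CCC[C@@H](C)[C@@H]1C[C@@H](OC(C)(C)OC)C(C)(C)O1
F3 | step 9 | tert-butyl{[(2E,6Z,11R)-7-{[(2-methoxypropan-2-yl)oxy]methyl}-11-{(2S,4R)-4-[(2-methoxypropan-2-yl)oxy]-5,5-dimethyloxolan-2-yl}-3-methyldodeca-2,6-dien-1-yl]oxy}dimethylsilane | COC(C)(C)OC/C(=C\CC/C(C)=C/CO[Si](C)(C)C(C)(C)C)CCC[C@@H](C)[C@@H]1C[C@@H](OC(C)(C)OC)C(C)(C)O1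
F4 | step 9 | (2Z,6E)-8-{[tert-butyl(dimethyl)silyl]oxy}-2-{(4R)-4-[(2S,4R)-4-hydroxy-5,5-dimethyloxolan-2-yl]pentyl}-6-methylocta-2,6-dien-1-ol | OC/C(=C\CC/C(C)=C/CO[Si](C)(C)C(C)(C)C)CCC[C@@H](C)[C@@H]1C[C@@H](O)C(C)(C)O1
F5 | step 3 | [(2E)-but-2-en-1-yl]bis[(1S,2R,3S,5S)-2,6,6-trimethylbicyclo[3.1.1]heptan-3-yl]borane | C/C=C/CB([C@H]1C[C@H]2C[C@@H]([C@@H]1C)C2(C)C)[C@H]1C[C@H]2C[C@@H]([C@@H]1C)C2(C)C
F6 | step 3 | (3R,4S)-3,7-dimethylocta-1,6-dien-4-yl bis[(1S,2R,3S,5S)-2,6,6-trimethylbicyclo[3.1.1]heptan-3-yl]borinate | C=C[C@@H](C)[C@H](CC=C(C)C)OB([C@H]1C[C@H]2C[C@@H]([C@@H]1C)C2(C)C)[C@H]1C[C@H]2C[C@@H]([C@@H]1C)C2(C)C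
F7 | step 5 | 9-[(3R)-3-{(2S,4R)-4-[(9-borabicyclo[3.3.1]nonan-9-yl)oxy]-5,5-dimethyloxolan-2-yl}butyl]-9-borabicyclo[3.3.1]nonane | C[C@H](CCB1C2CCCC1CCC2)[C@@H]1C[C@@H](OB2C3CCCC2CCC3)C(C)(C)O1
F8 | step 5 | 3-bromo-2-oxopropyl acetate | CC(=O)OCC(=O)CBr
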